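**Plan**
- Ring numbering used throughout: C1 = ketone carbon, C2 = alkenyl-bearing alkene carbon, C3 = CH2OH-bearing alkene carbon, C4 and C5 = carbinols, C6 = CH carrying the butenoic acid chain. Retrosynthetic cuts: C2–alkenyl (Suzuki), the enoate C=C (cross-metathesis), the ring bond C5–C6 (aldol-type closure), then C1–C6 (Grignard addition).
- Forward: a cyclopentenone that already holds C1–C5 receives the CH2O carbon at C3 and the C6 chain at C1. Its C1–C5 bond is then cut oxidatively and the chain is reclosed through C5–C6, a net one-carbon ring expansion to the cyclohexenone.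
- Enabling feature: the cis-4,5-diol. Held as a dioxolane across O4/O5, its oxygen on C5 directs the scission (C5 leaves as an oxygen-stabilised radical, then cation) and stores C5 at the aldehyde level as a cyclic oxocarbenium ion. C6 is the only enolizable carbon of the freed C1 ketone, because C2=C3 is the ring alkene.
- Stereochemistry: C4 is carried from the cyclopentenone; C5 follows from the enforced cis ring fusion; C6 from the Z enol ether and equilibrium control; the side-chain carbinol from (R)-propylene oxide; both chain alkenes are E from cross-metathesis.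
- End game: α-iodination, Suzuki coupling, one-pot BCl3 deprotection.

Key step: step 6

Remark: enone 1 (the 4S,5S enantiomer) and stannane 2 are taken as purchasable; otherwise 1 is reached from D-ribose by known ring-closing-metathesis sequences and 2 by benzylation of tributylstannylmethanol.

Step 1
Reactants: 1 (4S,5S)-4,5-O-isopropylidenecyclopent-2-enone; 2 tributyl[(benzyloxy)methyl]stannane
Product: 4 tertiary allylic alcohol (hydroxyl cis to the dioxolane oxygens), via (benzyloxy)methyllithium 3 (not isolated)
Conditions: 2, n-BuLi, THF, −78 °C; then 1, −78 °C; H2O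
Reagents that add atoms: none
Why: Tin–lithium exchange gives the α-alkoxy organolithium (a hydroxymethyl anion equivalent), which should add 1,2 to the enone from the convex face anti to the dioxolane; the new carbinol centre is erased in step 2.

Step 2
Reactants: 4 tertiary allylic alcohol
Product: 5 (4R,5R)-3-[(benzyloxy)methyl]-4,5-O-isopropylidenecyclopent-2-enone
Conditions: pyridinium chlorochromate [C5H5NH][CrO3Cl], 4 Å MS, CH2Cl2, rt
Reagents that add atoms: pyridinium chlorochromate, [O-][Cr](=O)(=O)Cl.c1cc[nH+]cc1 (supplies the carbonyl oxygen)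
Why: Oxidative 1,3-transposition of a tertiary allylic alcohol (Dauben–Babler oxidation) by [3,3] shift of the chromate ester and oxidation puts the carbonyl at the far allylic terminus, so the benzyloxymethyl group ends on the β-carbon next to the stereocentre that becomes C4; no stereocentre is touched.

Step 3
Reactants: 5 enone; 6 but-3-en-1-ylmagnesium bromide
Product: 7 tertiary cyclopentenol carrying the butenyl group on C1 (hydroxyl cis to the dioxolane oxygens)
Conditions: CeCl3, THF, −78 °C; H2O
Reagents that add atoms: none
Why: Organocerium 1,2-addition to the enone carbonyl should occur anti to the neighbouring dioxolane oxygen and without enolization; the Grignard carbon becomes C6, and the carbinol configuration is irrelevant because C1 returns to a ketone in step 5.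

Step 4
Reactants: 7 butenyl cyclopentenol; 8 tert-butyl methacrylate
Product: 9 (E)-enoate cyclopentenol
Conditions: second-generation Hoveyda–Grubbs catalyst RuCl2(=CH-C6H4-2-OiPr)(H2IMes) (cat.), 8 (excess), CH2Cl2, 40 °C
Reagents that add atoms: none
Why: Olefin cross-metathesis of the terminal alkene with the 1,1-disubstituted acrylate should give the trisubstituted enoate in the thermodynamically preferred E geometry, while the hindered trisubstituted ring alkene stays out of the reaction.

Step 5
Reactants: 9 (E)-enoate cyclopentenol
Product: 10 Z keto enone bearing a 5-acetoxy-2,2-dimethyl-1,3-dioxolan-4-yl group (both epimers at the acetoxy carbon)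
Conditions: PhI(OAc)2, I2, CH2Cl2, visible light, rt
Reagents that add atoms: (diacetoxyiodo)benzene, CC(=O)OI(OC(C)=O)c1ccccc1
Why: Hypoiodite β-fragmentation (Suárez reaction): the tertiary alkoxyl radical should cleave the C1–C5 bond, the only scission that gives an oxygen-stabilised dioxolanyl radical and an enone carbonyl, and oxidation of that radical with capture by acetate leaves C5 at the aldehyde level as an anomeric acetate, with the former ring alkene released in its cis (Z) geometry and C4 untouched.

Step 6
Reactants: 10 keto acetoxy acetal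
Product: 12 bicyclic cyclohexenone (4,5-O-isopropylidene; 4R,5S,6S in target numbering), via silyl enol ether 11 (not isolated)
Conditions: TMSOTf, iPr2NEt, CH2Cl2, −78 → −40 °C; aq. NaHCO3
Reagents that add atoms: none
Why: TMSOTf/iPr2NEt should convert the only enolizable α-carbon of ketone 10 (C6; C2 is sp2) into the (Z)-silyl enol ether, and the same Lewis acid ionizes the anomeric acetate to a 2,2-dimethyl-1,3-dioxolan-4-ylium (oxocarbenium) ion at C5, which the enol ether captures at carbon to forge C5–C6 before silyl loss returns the ketone. The closest known reaction type is the intramolecular Mukaiyama aldol-type addition of an enol silane to an oxocarbenium ion from an α-acetoxy ether, with one-pot enol silane formation. The cyclohexenone ring closes in the 6-(enolendo)-exo-trig mode. C5 is set by the tether: C6 can reach the cation only on the dioxolane face that carries C3, so the ring fusion, and with it the 4,5-diol, must be cis. C6 is set by the (Z)-enol ether reacting through an envelope transition state with the C4–O bond pseudoaxial (avoiding allylic strain with the C3 benzyloxymethyl group), which places the side chain pseudoequatorial and trans to the C5 oxygen; this should also be the more stable epimer at this enolizable centre. The step needs ionization of the acetoxy acetal in preference to the isopropylidene ketal and tert-butyl ester, secured by its much higher lability at −78 °C, and C- rather than O-capture, secured because C–C bond formation is irreversible while capture by the benzyl ether or enol oxygen is reversible.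

Step 7
Reactants: 12 bicyclic cyclohexenone
Product: 13 2-iodo enone
Conditions: I2, pyridine, DMAP (cat.), CH2Cl2, rt, dark
Reagents that add atoms: iodine, II
Why: Amine-promoted α-iodination of an enone (conjugate addition of the amine, iodination of the enolate, elimination) should place iodine on C2 for the coupling, the weak base leaving the β-alkoxy ketone intact.

Step 8
Reactants: 14 (R)-2-methyloxirane; 6 but-3-en-1-ylmagnesium bromide
Product: 15 (R)-hept-6-en-2-ol
Conditions: CuI (cat.), THF, −30 → 0 °C; H2O
Reagents that add atoms: none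
Why: Copper-catalysed epoxide opening by the Grignard reagent at the unsubstituted carbon leaves the stereocentre untouched, so it stays R.

Step 9
Reactants: 15 (R)-hept-6-en-2-ol; 16 4,4,5,5-tetramethyl-2-vinyl-1,3,2-dioxaborolane
Product: 17 (R,E)-7-(pinacolboryl)hept-6-en-2-ol
Conditions: second-generation Grubbs catalyst RuCl2(=CHPh)(PCy3)(H2IMes) (cat.), CH2Cl2, 40 °C
Reagents that add atoms: none
Why: Cross-metathesis of the terminal alkene with the vinyl boronate should give the (E)-alkenyl boronate, and the free hydroxyl is tolerated.

Step 10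
Reactants: 13 2-iodo enone; 17 (E)-alkenyl boronate
Product: 18 fully assembled, protected target
Conditions: Pd(dppf)Cl2 (cat.), AsPh3, Cs2CO3, DMF/THF/H2O, rt
Reagents that add atoms: none
Why: Suzuki–Miyaura coupling of a 2-iodoenone with an (E)-alkenyl boronate proceeds with retention of alkene geometry at room temperature under mild aqueous carbonate, conditions suited to base-sensitive α-iodoenones.

Step 11
Reactants: 18 protected target
Product: 19 pestallic acid O
Conditions: BCl3, C6HMe5, CH2Cl2, −78 °C; MeOH/H2O
Reagents that add atoms: none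
Why: BCl3 with pentamethylbenzene as cation scavenger cleaves the benzyl ether at low temperature and the same Lewis acid removes the isopropylidene ketal and the tert-butyl ester, so one operation should free the three masked hydroxyls and the acid without base or heat that would threaten the β-hydroxy ketone.

**Compound list**
1 | (3aS,6aS)-2,2-dimethyl-3a,6a-dihydro-4H-cyclopenta[d][1,3]dioxol-4-one | O=C1C=C[C@@H]2OC(C)(C)O[C@H]12 | starting material
2 | tributyl[(benzyloxy)methyl]stannane | CCCC[Sn](CCCC)(CCCC)COCc1ccccc1 | starting material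
3 | (benzyloxy)methyllithium | [Li]COCc1ccccc1 | intermediate
4 | (3aS,4S,6aS)-4-[(benzyloxy)methyl]-2,2-dimethyl-3a,6a-dihydro-4H-cyclopenta[d][1,3]dioxol-4-ol | O[C@]1(COCc3ccccc3)C=C[C@@H]2OC(C)(C)O[C@H]12 | intermediate
5 | (3aR,6aR)-6-[(benzyloxy)methyl]-2,2-dimethyl-3a,6a-dihydro-4H-cyclopenta[d][1,3]dioxol-4-one | O=C1C=C(COCc3ccccc3)[C@H]2OC(C)(C)O[C@@H]12 | intermediate
6 | but-3-en-1-ylmagnesium bromide | C=CCC[Mg]Br | starting material
7 | (3aR,4S,6aR)-6-[(benzyloxy)methyl]-4-(but-3-en-1-yl)-2,2-dimethyl-3a,6a-dihydro-4H-cyclopenta[d][1,3]dioxol-4-ol | O[C@@]1(CCC=C)C=C(COCc3ccccc3)[C@H]2OC(C)(C)O[C@@H]12 | intermediate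
8 | tert-butyl methacrylate | C=C(C)C(=O)OC(C)(C)C | starting material
9 | tert-butyl (E)-5-[(3aR,4S,6aR)-6-[(benzyloxy)methyl]-4-hydroxy-2,2-dimethyl-3a,6a-dihydro-4H-cyclopenta[d][1,3]dioxol-4-yl]-2-methylpent-2-enoate | O[C@@]1(CC/C=C(\C)C(=O)OC(C)(C)C)C=C(COCc3ccccc3)[C@H]2OC(C)(C)O[C@@H]12 | intermediate
10 | tert-butyl (2E,7Z)-8-[(4R)-5-acetoxy-2,2-dimethyl-1,3-dioxolan-4-yl]-9-(benzyloxy)-2-methyl-6-oxonona-2,7-dienoate (both epimers at the acetoxy carbon) | CC(=O)OC1OC(C)(C)O[C@@H]1/C(COCc2ccccc2)=C\C(=O)CC/C=C(\C)C(=O)OC(C)(C)C | intermediate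
11 | trimethylsilyl enol ether of 10 (silyloxy group cis to the chain CH2 on the new enol double bond) | CC(=O)OC1OC(C)(C)O[C@@H]1/C(COCc2ccccc2)=C\C(O[Si](C)(C)C)=C\C/C=C(\C)C(=O)OC(C)(C)C | intermediate
12 | tert-butyl (E)-4-[(3aS,4S,7aR)-7-[(benzyloxy)methyl]-2,2-dimethyl-5-oxo-3a,4,5,7a-tetrahydro-1,3-benzodioxol-4-yl]-2-methylbut-2-enoate | CC(C)(C)OC(=O)/C(C)=C/C[C@@H]1C(=O)C=C(COCc3ccccc3)[C@H]2OC(C)(C)O[C@@H]12 | intermediate
13 | 6-iodo derivative of 12 (iodine on the enone α-carbon, C2 in target numbering) | CC(C)(C)OC(=O)/C(C)=C/C[C@@H]1C(=O)C(I)=C(COCc3ccccc3)[C@H]2OC(C)(C)O[C@@H]12 | intermediate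
14 | (R)-2-methyloxirane | C[C@@H]1CO1 | starting material
15 | (R)-hept-6-en-2-ol | C[C@@H](O)CCCC=C | intermediate
16 | 4,4,5,5-tetramethyl-2-vinyl-1,3,2-dioxaborolane | C=CB1OC(C)(C)C(C)(C)O1 | starting material
17 | (R,E)-7-(4,4,5,5-tetramethyl-1,3,2-dioxaborolan-2-yl)hept-6-en-2-ol | C[C@@H](O)CCC/C=C/B1OC(C)(C)C(C)(C)O1 | intermediate
18 | 13 with iodine replaced by the (1E,6R)-6-hydroxyhept-1-en-1-yl group | CC(C)(C)OC(=O)/C(C)=C/C[C@@H]1C(=O)C(/C=C/CCC[C@@H](C)O)=C(COCc3ccccc3)[C@H]2OC(C)(C)O[C@@H]12 | intermediate
19 | pestallic acid O | C/C(=C\C[C@@H]1C(=O)C(/C=C/CCC[C@@H](C)O)=C(CO)[C@@H](O)[C@H]1O)C(=O)O | target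

Total step count: 11. Longest linear sequence: 9 (steps 1–7, 10, 11).

**Steps most likely to fail**

Step 6. The dioxolanyl cation may be diverted before C6 attacks (capture by the enol or ether oxygen, opening of the ketal). The cis enone geometry needed for closure may also already have been eroded by iodine atoms in step 5. The fallback replaces the radical scission by a two-electron glycol cleavage and closes the ring on a free aldehyde; it sets out from 9, comes back at 12 and also bypasses step 5. Mild ketal hydrolysis (PPTS, MeOH) should give the all-cis triol F1. Silylation of the less hindered allylic C4 hydroxyl (TESCl, imidazole, −20 °C) gives the mono-silyl ether F2. Cleavage of the remaining vicinal C1/C5 diol (NaIO4, THF/H2O) gives the Z keto aldehyde F3. A titanium enolate aldol (TiCl4, iPr2NEt, CH2Cl2, −78 °C) then forms C5–C6 to give the β-hydroxy ketone F4. Finally PPTS with 2,2-dimethoxypropane in acetone exchanges the silyl ether for the isopropylidene ketal, which only the cis-4,5-diol can form, giving 12. This closure lacks the ring-fusion control of the main route, so the cis isomer is sorted at the ketalization.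

Step 7. Conjugate addition of the amine to the β,β-disubstituted enone may be slow, and long exposure to base may expel the C5 oxygen and lead to aromatization. The fallback brings the halogen in before the ring expansion; it sets out from 5 and comes back at 13. Iodination of the robust cyclopentenone 5 (I2, pyridine, CH2Cl2) should give the 2-iodo cyclopentenone F5. Steps 3–6 are then run on the iodide: organocerium addition of 6 gives the iodo cyclopentenol F6, cross-metathesis with 8 gives the iodo enoate F7, and hypoiodite fragmentation gives the iodo keto acetoxy acetal F8. Closure under the conditions of step 6, through the iodo silyl enol ether F9, then gives 13 directly.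

Step 11. The Lewis acid may ionize or chlorinate the allylic positions, or dehydrate the β-hydroxy ketone, while three groups are removed at once. The fallback stages the deprotection, protic first and oxidative second; it sets out from 18 and comes back at 19. Aqueous TFA (TFA/H2O/CH2Cl2, 0 °C) should remove the ketal and the tert-butyl ester to give the benzyl ether of the target F10. Visible-light-promoted debenzylation with DDQ (CH2Cl2/H2O, green light) then frees the hydroxymethyl group.

**Further compounds**
F1 | step 6 | tert-butyl (E)-5-[3-[(benzyloxy)methyl]-1,4,5-trihydroxycyclopent-2-en-1-yl]-2-methylpent-2-enoate (all three hydroxyls cis; ketal-free 9) | O[C@@]1(CC/C=C(\C)C(=O)OC(C)(C)C)C=C(COCc2ccccc2)[C@@H](O)[C@H]1O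
F2 | step 6 | 4-O-triethylsilyl ether of F1 | O[C@@]1(CC/C=C(\C)C(=O)OC(C)(C)C)C=C(COCc2ccccc2)[C@@H](O[Si](CC)(CC)CC)[C@H]1O
F3 | step 6 | tert-butyl (2E,7Z)-9-(benzyloxy)-2-methyl-6-oxo-8-[(1R)-2-oxo-1-(triethylsilyloxy)ethyl]nona-2,7-dienoate | O=C[C@H](O[Si](CC)(CC)CC)/C(COCc1ccccc1)=C\C(=O)CC/C=C(\C)C(=O)OC(C)(C)C
F4 | step 6 | 5-hydroxy-4-(triethylsilyloxy) analogue of 12 without the ketal (4,5-cis, 5,6-trans) | CC(C)(C)OC(=O)/C(C)=C/C[C@@H]1C(=O)C=C(COCc2ccccc2)[C@@H](O[Si](CC)(CC)CC)[C@H]1O
F5 | step 7 | (3aR,6aR)-6-[(benzyloxy)methyl]-5-iodo-2,2-dimethyl-3a,6a-dihydro-4H-cyclopenta[d][1,3]dioxol-4-one | O=C1C(I)=C(COCc3ccccc3)[C@H]2OC(C)(C)O[C@@H]12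
F6 | step 7 | 5-iodo analogue of 7 (same configuration) | O[C@@]1(CCC=C)C(I)=C(COCc3ccccc3)[C@H]2OC(C)(C)O[C@@H]12
F7 | step 7 | 5-iodo analogue of 9 (same configuration) | O[C@@]1(CC/C=C(\C)C(=O)OC(C)(C)C)C(I)=C(COCc3ccccc3)[C@H]2OC(C)(C)O[C@@H]12
F8 | step 7 | 7-iodo analogue of 10 (ketone carbonyl and dioxolane cis on the iodoalkene) | CC(=O)OC1OC(C)(C)O[C@@H]1/C(COCc2ccccc2)=C(/I)C(=O)CC/C=C(\C)C(=O)OC(C)(C)C
F9 | step 7 | 7-iodo analogue of silyl enol ether 11 | CC(=O)OC1OC(C)(C)O[C@@H]1/C(COCc2ccccc2)=C(/I)\C(O[Si](C)(C)C)=C\C/C=C(\C)C(=O)OC(C)(C)C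
F10 | step 11 | benzyl ether of 19 at the C3 hydroxymethyl group | C/C(=C\C[C@@H]1C(=O)C(/C=C/CCC[C@@H](C)O)=C(COCc2ccccc2)[C@@H](O)[C@H]1O)C(=O)O
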